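## Retrosynthetic overview

1. The target is 3,4,7-tribromo-2-chloro-1H-indole. The benzene ring is bought with both bromines in place, so only the pyrrole ring (N1, C2, C3, C3a, C7a) is built. C3–Br is cut first, as a late electrophilic bromination of the N–H indole.
2. Feature used: C2 of the pyrrole ring has only three neighbours, N1, C3 and Cl. It is an isolated carbon at the trihalomethane oxidation level, so it is excised as CHCl3 by breaking C2–C3 and N1–C2 (formal [4+1]).
3. The four-atom partner N1–C7a–C3a–C3 is an N-tosyl aza-ortho-quinone methide, released by base from the 3,6-dibromo-2-(chloromethyl)sulfonanilide.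
4. That sulfonanilide comes from 3,6-dibromo-2-fluorobenzaldehyde (SNAr with TsNH2, NaBH4, SOCl2). The aldehyde comes from 1,4-dibromo-2-fluorobenzene and DMF by lithiation between F and Br.
5. Ring order: the carbocycle is purchased and the pyrrole ring is closed in the key step.

Key step: step 5

Assumption: the target is planar and has no stereogenic element, so the request for a single enantiomer calls for no stereocontrol and the SMILES defines the compound fully.

## Route

Step 1
Reactants: 1 1,4-dibromo-2-fluorobenzene; 2 N,N-dimethylformamide
Product: 4 3,6-dibromo-2-fluorobenzaldehyde, via 3,6-dibromo-2-fluorophenyllithium 3 (not isolated)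
Conditions: LDA (1.1 equiv), THF, −78 °C; 2 (1.5 equiv), −78 °C; 1 M HCl
Reagents that add atoms: N,N-dimethylformamide, CN(C)C=O
Why: Directed ortho-lithiation followed by DMF formylation: the one C–H flanked by F and Br is by far the most acidic, the amide base LDA deprotonates without Br/Li exchange, and at −78 °C aryllithium 3 should be trapped before aryne formation or halogen dance.

Step 2
Reactants: 4 3,6-dibromo-2-fluorobenzaldehyde; 5 p-toluenesulfonamide
Product: 6 N-(3,6-dibromo-2-formylphenyl)-4-methylbenzenesulfonamide
Conditions: 5 (1.2 equiv), dry K2CO3 (2.5 equiv), DMSO, 90 °C; dilute HCl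
Reagents that add atoms: p-toluenesulfonamide, Cc1ccc(cc1)S(N)(=O)=O
Why: SNAr (addition–elimination through a Meisenheimer adduct): the formyl group ortho to C–F stabilises the adduct, fluoride leaves far faster than either bromide, the product is parked as its unreactive anion, and bringing nitrogen in already tosylated avoids sulfonylating a deactivated, di-ortho-substituted aniline.

Step 3
Reactants: 6 N-(3,6-dibromo-2-formylphenyl)-4-methylbenzenesulfonamide
Product: 7 N-[3,6-dibromo-2-(hydroxymethyl)phenyl]-4-methylbenzenesulfonamide
Conditions: NaBH4 (1.5 equiv), THF–MeOH, 0 °C; aq NH4Cl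
Reagents that add atoms: none
Why: Borohydride reduction of an aromatic aldehyde, which leaves the aryl bromides and the sulfonamide untouched (the extra hydride covers the acidic N–H).

Step 4
Reactants: 7 N-[3,6-dibromo-2-(hydroxymethyl)phenyl]-4-methylbenzenesulfonamide; 8 thionyl chloride
Product: 9 N-[3,6-dibromo-2-(chloromethyl)phenyl]-4-methylbenzenesulfonamide
Conditions: 8 (2 equiv), CH2Cl2, 0 → 40 °C; evaporation, no basic wash, used without chromatography
Reagents that add atoms: thionyl chloride, O=S(Cl)Cl
Why: Deoxychlorination through the chlorosulfite ester, the standard access to N-sulfonyl 2-(chloromethyl)anilines; the acidic medium keeps nitrogen protonated so that no quinone methide forms early, and the base-free work-up preserves the chloride.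

Step 5
Reactants: 9 N-[3,6-dibromo-2-(chloromethyl)phenyl]-4-methylbenzenesulfonamide; 10 chloroform
Product: 15 4,7-dibromo-2-chloro-1-tosylindole, via aza-ortho-quinone methide 11 (not isolated), via trichloroethyl sulfonanilide 12 (not isolated), via dichlorovinyl sulfonanilide 13 (not isolated), via chloroethynyl sulfonanilide 14 (not isolated)
Conditions: 10 (10 equiv), KOtBu (2.5 equiv, 1 M in THF, syringe pump), DMF, −40 → 0 °C; CHCl3/THF removed in vacuo; KOtBu (2.5 equiv), 0 °C → rt; aq NH4Cl
Reagents that add atoms: chloroform, ClC(Cl)Cl
Why: Proposed new method: the first equivalent of KOtBu deprotonates the sulfonamide of 9, whose anion expels the benzylic chloride (1,4-elimination) to give 11, while further base turns the excess chloroform into Cl3C−, which adds to the exocyclic CH2 with rearomatisation and forms C2–C3 in 12 (a direct SN2 on 9 would give the same adduct). In the second stage E2 loss of HCl across CH2–CCl3 gives 13 and an anti-elimination gives chloroalkyne 14, a detour planned deliberately because direct 5-endo-trig vinylic substitution, reliable for difluorovinyl groups, cannot be counted on for a dichlorovinyl group. The sulfonamide anion then closes the pyrrole ring by 5-endo-dig addition to the chlorine-bearing alkyne carbon (N1–C2; the 4-exo alternative is geometrically excluded) and tBuOH protonates the C3 vinyl anion, so the balance is 9 + CHCl3 − 3 HCl and no stereocentre arises. The closest known reaction types are the [4+1] annulation of N-sulfonyl aza-ortho-quinone methides with sulfur ylides, the conjugate addition of Cl3C− to electron-poor alkenes, the dehydrochlorination of 2,2,2-trichloroethylarenes and the base-mediated cyclisation of 2-(gem-dihalovinyl)sulfonanilides to 2-haloindoles. The step needs carbon attack by Cl3C− to outrun its α-elimination to dichlorocarbene, the self-reaction of 11 and capture by tBuOH; the substrate helps because the unsubstituted CH2 of 11 is the only site whose attack restores aromaticity, the two bromines lower its LUMO, and the sulfonamide anion is stabilised and flanked on both sides, hence a poor intermolecular N-nucleophile. Low temperature, DMF (which prolongs the life of Cl3C−), tenfold chloroform and slow base addition support this, and chloroform is stripped before the second stage so that the base is not consumed and no carbene meets the indole.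

Step 6
Reactants: 15 4,7-dibromo-2-chloro-1-tosylindole
Product: 16 4,7-dibromo-2-chloro-1H-indole
Conditions: 2 M aq NaOH (3 equiv), 1,4-dioxane, 40 °C; aq NH4Cl to pH 7, kept cold and dark, used at once
Reagents that add atoms: none
Why: Alkaline hydrolysis of an N-sulfonylindole by attack of hydroxide at sulfur, eased here because the trihalogenated indolide is a good leaving group and the tosyl group is squeezed between C2–Cl and C7–Br; the neutral work-up avoids acid hydrolysis of the 2-chloroindole to the oxindole.

Step 7
Reactants: 16 4,7-dibromo-2-chloro-1H-indole; 17 N-bromosuccinimide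
Product: 18 3,4,7-tribromo-2-chloro-1H-indole (target)
Conditions: 17 (1.0 equiv), DMF, 0 °C, dark
Reagents that add atoms: N-bromosuccinimide, O=C1CCC(=O)N1Br
Why: Electrophilic aromatic bromination of an N–H indole: C3 is the only free pyrrole position and far more nucleophilic than C5/C6 of the dibrominated benzene ring, in line with the known NBS bromination of 2-chloroindole to 3-bromo-2-chloroindole.

## Compound list

1 | 1,4-dibromo-2-fluorobenzene | Fc1cc(Br)ccc1Br | starting material
2 | N,N-dimethylformamide | CN(C)C=O | starting material
3 | 3,6-dibromo-2-fluorophenyllithium | [Li]c1c(F)c(Br)ccc1Br | intermediate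
4 | 3,6-dibromo-2-fluorobenzaldehyde | O=Cc1c(F)c(Br)ccc1Br | intermediate
5 | p-toluenesulfonamide | Cc1ccc(cc1)S(N)(=O)=O | starting material
6 | N-(3,6-dibromo-2-formylphenyl)-4-methylbenzenesulfonamide | Cc1ccc(cc1)S(=O)(=O)Nc1c(Br)ccc(Br)c1C=O | intermediate
7 | N-[3,6-dibromo-2-(hydroxymethyl)phenyl]-4-methylbenzenesulfonamide | Cc1ccc(cc1)S(=O)(=O)Nc1c(Br)ccc(Br)c1CO | intermediate
8 | thionyl chloride | O=S(Cl)Cl | starting material
9 | N-[3,6-dibromo-2-(chloromethyl)phenyl]-4-methylbenzenesulfonamide | Cc1ccc(cc1)S(=O)(=O)Nc1c(Br)ccc(Br)c1CCl | intermediate
10 | chloroform | ClC(Cl)Cl | starting material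
11 | N-(2,5-dibromo-6-methylidenecyclohexa-2,4-dien-1-ylidene)-4-methylbenzenesulfonamide (aza-ortho-quinone methide) | C=C1C(Br)=CC=C(Br)C1=NS(=O)(=O)c1ccc(C)cc1 | intermediate
12 | N-[3,6-dibromo-2-(2,2,2-trichloroethyl)phenyl]-4-methylbenzenesulfonamide (present as its N-potassium salt) | Cc1ccc(cc1)S(=O)(=O)Nc1c(Br)ccc(Br)c1CC(Cl)(Cl)Cl | intermediate
13 | N-[3,6-dibromo-2-(2,2-dichloroethenyl)phenyl]-4-methylbenzenesulfonamide (present as its N-potassium salt) | Cc1ccc(cc1)S(=O)(=O)Nc1c(Br)ccc(Br)c1C=C(Cl)Cl | intermediate
14 | N-[3,6-dibromo-2-(chloroethynyl)phenyl]-4-methylbenzenesulfonamide (present as its N-potassium salt) | Cc1ccc(cc1)S(=O)(=O)Nc1c(Br)ccc(Br)c1C#CCl | intermediate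
15 | 4,7-dibromo-2-chloro-1-tosylindole | Cc1ccc(cc1)S(=O)(=O)n1c(Cl)cc2c(Br)ccc(Br)c12 | intermediate
16 | 4,7-dibromo-2-chloro-1H-indole | Clc1cc2c(Br)ccc(Br)c2[nH]1 | intermediate
17 | N-bromosuccinimide | O=C1CCC(=O)N1Br | starting material
18 | 3,4,7-tribromo-2-chloro-1H-indole | Clc1[nH]c2c(Br)ccc(Br)c2c1Br | target

Total step count: 7
Longest linear sequence: 7

## Steps most likely to fail

**Step 5 (key step).**
- What may go wrong: the trichloromethyl anion may decay to dichlorocarbene before the quinone methide is released.
- The quinone methide may instead self-condense or be captured by tert-butanol.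
- The second stage may stall before ring closure, or begin to strip the tosyl group.
- Fallback, known chemistry without the one-carbon insertion: it sets out from aldehyde 6. Wittig methoxymethylenation (methoxymethyltriphenylphosphonium chloride, NaHMDS in excess to cover the N–H, THF, 0 °C) would give N-[3,6-dibromo-2-(2-methoxyethenyl)phenyl]-4-methylbenzenesulfonamide F1. Catalytic TsOH in toluene at 80 °C would cyclise it with loss of methanol to 4,7-dibromo-1-tosylindole F2. C2-lithiation with LDA at −78 °C followed by hexachloroethane would then give 15, where the route is rejoined.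

**Step 2.**
- What may go wrong: substitution may be sluggish at a C–F bond flanked on both sides, or base may induce loss of the formyl group from the 2,6-disubstituted benzaldehyde.
- Fallback, forming C–N before N–S: it sets out from 4. Ammonia in DMSO (sealed tube, 80 °C), with mild acidic hydrolysis of the imine, would give 2-amino-3,6-dibromobenzaldehyde F3. Its anilide anion (NaH, 2 equiv, THF, 0 °C) would be sulfonylated with p-toluenesulfonyl chloride to give 6, where the route is rejoined.

**Step 6.**
- What may go wrong: the C3-unsubstituted N–H 2-chloroindole may degrade while it is liberated and worked up, by hydrolysis towards the oxindole, air oxidation or oligomerisation.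
- Fallback, inverting the order of the last two operations: it sets out from 15. Bromination at C3 with Br2 in CH2Cl2–AcOH would give 3,4,7-tribromo-2-chloro-1-tosylindole F4. Aqueous NaOH in dioxane would then remove the tosyl group and give 18 directly, so that 16 is never handled.

Further compounds
F1 | step 5 | N-[3,6-dibromo-2-(2-methoxyethenyl)phenyl]-4-methylbenzenesulfonamide (E/Z mixture) | COC=Cc1c(Br)ccc(Br)c1NS(=O)(=O)c1ccc(C)cc1
F2 | step 5 | 4,7-dibromo-1-tosylindole | Cc1ccc(cc1)S(=O)(=O)n1ccc2c(Br)ccc(Br)c12
F3 | step 2 | 2-amino-3,6-dibromobenzaldehyde | Nc1c(Br)ccc(Br)c1C=O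
F4 | step 6 | 3,4,7-tribromo-2-chloro-1-tosylindole | Cc1ccc(cc1)S(=O)(=O)n1c(Cl)c(Br)c2c(Br)ccc(Br)c12
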